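## Conventions and compound key

Positions follow eremophilane numbering: C1, C2 ring CH2; C3 CH–OAc; C4 CH–CH3 (methyl C15); C5 quaternary C–CH3 (methyl C14); C6 alkene CH; C7 acetyl-bearing alkene carbon (acetyl C11, C12; C13 is the carbon that is lost); C8 ketone; C9 CH–O-angeloyl; C10 C–OH. Ring A is C5 to C10, ring B is C1 to C5 plus C10. β is the face of the C5 methyl.

Key: 1 farnesol; 2 farnesyl chloride; 3 farnesyl diphosphate; 4 germacrene A; 5 (+)-aristolochene; 6 C8 ketone; 7 3β-alcohol; 8 3β-acetate; 9 8β-allylic alcohol; 10 epoxy alcohol; 11 epoxy ketone; 12 angelic acid; 13 9α-angelate with free 10β-hydroxyl; 14 β-diketone; 15 selenide; 16 selenoxide; 17 target.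

## Analysis of the target

The target is a cis-fused decalin. Ring A (C5–C10) is a cyclohexenone with the C8 ketone, the C6=C7 alkene bearing an acetyl group on C7, the angelate on C9 and a tertiary hydroxyl on C10. Ring B (C1–C5, C10) is saturated and carries the acetate on C3 and the methyls on C4 and C5.

The five stereocentres form one chain, C3–C4–C5–C10–C9. The 3-acetoxy, 4-methyl, 5-methyl and 10-hydroxy groups are all β; the C9 ester is α, trans to the C10 hydroxyl (3S,4R,5R,9S,10R). C5 and C10 are adjacent fully substituted carbons.

Sensitive groups are the Z-configured angelate (isomerises to the tiglate), the aldol-type pair C8 ketone/C10 hydroxyl (dehydration, retro-aldol), the C6=C7 alkene between two carbonyls (a strong Michael acceptor), and two different esters that must stay distinct.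

The synthesis is hard for two reasons. The C3 oxygen has no functional neighbour. The dense oxidation of ring A must be built in an order that keeps base away from the acidic C7 and C9 positions.

The strategy rests on one observation. Without its oxygens, and with one carbon added to the acetyl group, the molecule is a 4β,5β-dimethyl decalin with a three-carbon branch on C7. That is the skeleton and configuration of (+)-aristolochene, so the target is a 13-nor-aristolochane. The C9=C10 alkene of that hydrocarbon lies where the C8, C9 and C10 oxygens are needed.

## Retrosynthetic reasoning

**17 to 14.** The C6=C7 alkene is removed first. It is the most electrophilic site of the target and would not survive nucleophiles, so it is made last. The forward reaction is a dehydrogenation at C7, the carbon between the two carbonyls of 14, through selenide 15 and selenoxide 16. Only C6 carries a β-hydrogen, so the alkene can form in one place only.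

**14 to 13.** The acetyl group is traced to an isopropenyl group by adding C13 back to C11. This exposes the nor-sesquiterpene as a cleaved aristolochane. The forward cleavage must take the 1,1-disubstituted alkene of 13 and leave the conjugated angelate alkene alone.

**13 to 11 and 12.** The C9–O bond is cut. The acid 12 enters as a carboxylate nucleophile at C9 of the epoxy ketone 11. C9 is α to the C8 carbonyl and open to backside attack; C10 is fully substituted and is not. Inversion at C9 gives the α ester and releases the 10β-hydroxyl, so both centres and their trans relation come from one epoxide. Acylating a hindered alcohol with an activated derivative of 12, with its risk of Z-to-E isomerisation, is avoided.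

**11 to 10 to 9 to 8.** The epoxide is taken back to the C9=C10 alkene, and C8 is moved between ketone and alcohol. Base-mediated nucleophilic epoxidation of enone 8 would be one step shorter but is not used. In 8 the C7 hydrogen is α to the ketone and allylic to the isopropenyl group. Base would epimerise C7, move the alkene into conjugation (after which the later cleavage would give the wrong ketone), and attack the acetate. Instead 8 is reduced to the 8β-alcohol 9, whose hydroxyl directs the epoxidation to the β face to give 10. A neutral oxidation then returns the ketone in 11. The extra two steps buy facial control by a directing group and a base-free sequence.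

**8 to 7 to 6.** The C3–O bond is cut. C3 has no functional neighbour that chemical reagents could use, so the forward step is an enzymatic C–H hydroxylation of 6. It must select C3 and the β hydrogen. Acetylation of 7 then gives 8.

**6 to 5.** The C8 carbonyl is removed. The forward reaction is an allylic oxidation of the C9=C10 alkene of 5 at the methylene next to its CH terminus.

**5 to 3 (through 4).** This is the key disconnection. The C6–C7 and C5–C10 bonds are cut and methyl C14 is returned from C5 to C10. Both rings open and the three stereocentres of 5 disappear, leaving the achiral, acyclic diphosphate 3. The forward reaction must fold the chain, close ring A and ring B, shift a hydride and a methyl group, and end by loss of a proton at C9.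

**3 to 2 to 1.** The diphosphate is cut at the C–O bond to the allylic chloride 2, and 2 is cut to the commercial alcohol 1. Both forward steps are substitutions at a primary allylic carbon that must not scramble the alkene geometry.

## Alternatives that were turned down

**Alternative 1:** The disconnection is the C5–C14 bond, the angular methyl. In the forward step Bu3SnH and AIBN convert the (bromomethyl)dimethylsilyl ether A2, which hangs on the C10 oxygen of a C4=C5 enone, into an α-silyl radical. The radical adds 5-exo to C5 and gives the cis-fused oxasilolane A1.
- For it: the tether can only reach the face of its own oxygen, so the cis relation between the C5 methyl and the C10 hydroxyl is enforced by ring strain. A1 already has a C3 carbonyl and a C8 oxygen, so no C–H oxidation is needed at C3.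
- Against it: the radical must attack a fully substituted alkene carbon and create a quaternary centre beside the fully substituted C10; direct reduction of the radical competes. C4 is set only by hydrogen-atom transfer to an α-keto radical and stays epimerisable. The C–Si bond must be cleaved to C–H at a neopentyl carbon. A2 needs its own asymmetric synthesis. Ring A still lacks the C7 acetyl, the C6=C7 alkene and the C9 oxygen.
- Comparison: this route is stronger on the C5/C10 relation and on the C3 oxygen. The chosen route offers both rings, the C4/C5 methyls and the C7 branch with absolute configuration in one step, three steps from 1.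

**Alternative 2:** The disconnection is the C1–C10 bond. In the forward step Et2Zn or Ti(OiPr)4 opens the cyclopropanol A4 to a homoenolate with the metal on C1. This adds to the C10 ketone, closing ring B and giving the hydroxy ketone A3.
- For it: the tertiary alcohol and ring B form together, and A3 carries oxygen at C3, C8 and C10.
- Against it: zinc and titanium homoenolates are weak nucleophiles, and the C10 ketone sits beside the quaternary C5. Protonation to the open ethyl ketone and β-hydride elimination compete with six-membered ring closure. Nothing forces the hydroxyl to end up cis to the C5 methyl. The C4/C5 pair, a tertiary centre beside a quaternary one, must already be present in A4 with absolute control; the step does not solve it.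
- Comparison: this route is stronger on oxygenation pattern. The chosen route has the enzyme set C4, C5 and C7 while it forms three skeletal bonds, and pays for that with a C–H oxidation at C3.

**Alternative 3:** The disconnections are C4–C15 and C5–C6 on a monocyclic ring B. In the forward step Cu(OTf)2 with a chiral phosphoramidite transfers methyl from AlMe3 to C4 of the enone A6. The aluminium enolate is activated with MeLi and allylated at C5, anti to the new methyl, to give the ketone A5.
- For it: small-molecule catalysis that should scale, with the cis methyls set by anti alkylation. A5 carries the C3 oxygen as a ketal and the C10 carbonyl. No enzyme is needed.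
- Against it: no ring is formed. Ring A must be built from the allyl group plus one more carbon and closed onto C10 with control of the carbinol configuration, then oxidised at C8 and C9 and acylated at C7. The β-carbon of A6 is flanked by the ketal carbon, so rate and enantioselectivity of the methyl transfer are uncertain. Alkylating a hindered aluminium enolate to a quaternary centre is slow.
- Comparison: this route is stronger on predictability and on the C3 oxygen. The chosen route delivers the whole bicyclic skeleton, including the C7 branch, in one bond-forming event and needs far fewer C–C bond-forming steps.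

Key step: step 3

## Assumptions

- A cytochrome P450 BM3 variant that hydroxylates C3 of 6 with removal of the β (axial) hydrogen is assumed to be found by screening a mutant panel; the fallback for step 5 covers other outcomes.
- The diphosphate 3 is handled as its trisammonium salt, the form in which it is water-soluble and accepted by the cyclase.
- All eremophilane intermediates keep the configuration of 5 at C4 and C5 (both methyls β) and at C7 (isopropenyl α) unless stated otherwise.

## Route

Step 1
Reactants: 1 (2E,6E)-farnesol
Product: 2 (2E,6E)-farnesyl chloride
Conditions: NCS, Me2S, CH2Cl2, −40 → 0 °C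
Reagents that add atoms: N-chlorosuccinimide, O=C1CCC(=O)N1Cl
Why: Corey–Kim chlorination: the alkoxysulfonium salt is displaced by chloride at the primary carbon under neutral conditions, so neither allylic transposition nor E/Z scrambling is expected.

Step 2
Reactants: 2 (2E,6E)-farnesyl chloride
Product: 3 (2E,6E)-farnesyl diphosphate as trisammonium salt
Conditions: (Bu4N)3HP2O7, MeCN, 25 °C; then Dowex 50W-X8 (NH4+ form), aq. NH4HCO3/iPrOH; cellulose chromatography
Reagents that add atoms: tris(tetrabutylammonium) hydrogen diphosphate, CCCC[N+](CCCC)(CCCC)CCCC.CCCC[N+](CCCC)(CCCC)CCCC.CCCC[N+](CCCC)(CCCC)CCCC.OP(=O)([O-])OP(=O)([O-])[O-]; ammonium hydrogen carbonate (gives the counter-ions), [NH4+].OC(=O)[O-]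
Why: SN2 displacement of the primary allylic chloride by the diphosphate anion in a dipolar aprotic solvent, the standard diphosphorylation of allylic halides; cation exchange gives the water-soluble ammonium salt.

Step 3
Reactants: 3 (2E,6E)-farnesyl diphosphate as trisammonium salt
Product: 5 (+)-aristolochene = (4S,5R,7S)-eremophila-9,11-diene, via (S)-germacrene A 4 (not isolated)
Conditions: recombinant aristolochene synthase (Penicillium roqueforti enzyme, expressed in E. coli), MgCl2, Tris·HCl buffer pH 7.5, pentane overlay, 25 °C
Reagents that add atoms: none
Why: Magnesium ions bound in the active site pull off the diphosphate of 3; the distal alkene attacks the allyl cation so that the C6–C7 bond and a ten-membered ring form, and loss of a proton from C12 leaves enzyme-bound 4. Protonation of 4 at C1 gives the C10 cation, which the C4=C5 alkene attacks across the ring, forming the C5–C10 bond and the eudesmyl cation at C4. A 1,2-hydride shift from C5 to C4, a 1,2-shift of methyl C14 from C10 to C5 and loss of a proton from C9 then give 5 with its C9=C10 alkene. The closest known reaction type is the cationic polyene cyclisation of a magnesium-dependent sesquiterpene cyclase, and this conversion is the native reaction of the enzyme. The ten-membered ring closes exo with respect to the attacking alkene (cation on the exocyclic C11); the transannular bond then creates both six-membered rings at once, endo for ring B (C4 and C5 inside) and exo for ring A (C4 outside). C7 is fixed by the alkene face that the folded chain presents in the first closure, C4 by suprafacial delivery of the hydride to the α face (methyl C15 β), and C5 by migration of C14 on the β face anti to the departed hydride; all three follow from the fold imposed by the active-site contour, hence 4S,5R,7S. The step needs product fidelity, that is quenching only after both shifts and only by deprotonation at C9; the enzyme secures this by shielding the cations from water and placing its base next to C9, and small amounts of released 4 or of the 1(10)-alkene isomer would be removed on AgNO3-impregnated silica.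

Step 4
Reactants: 5 (+)-aristolochene
Product: 6 (4S,5R,7S)-eremophila-9,11-dien-8-one
Conditions: CrO3, 3,5-dimethylpyrazole, CH2Cl2, −20 °C
Reagents that add atoms: chromium trioxide, O=[Cr](=O)=O
Why: Allylic oxidation with the CrO3–dimethylpyrazole complex attacks the methylene attached to the CH end of a trisubstituted ring alkene (as steroidal 5-enes give 7-ketones and valencene gives nootkatone), which places the carbonyl at C8 and not at C1. The isopropenyl group and the stereocentres are not touched, and the cold, non-basic medium should keep the isopropenyl alkene out of conjugation.

Step 5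
Reactants: 6 (4S,5R,7S)-eremophila-9,11-dien-8-one
Product: 7 3β-hydroxyeremophila-9,11-dien-8-one (3S,4R,5R,7S)
Conditions: P450 BM3 (CYP102A1) variant from a screening panel, NADP+ (cat.), D-glucose, glucose dehydrogenase, air, phosphate buffer pH 7.5, 2% EtOH, 25 °C
Reagents that add atoms: dioxygen, O=O
Why: Cytochrome P450 C–H hydroxylation: hydrogen abstraction by the iron–oxo haem and oxygen rebound, with retention. Engineered P450 BM3 variants hydroxylate C3 of terpenoid decalins, and fungal eremophilane pathways oxygenate C3 of this very skeleton. Site and face (loss of the axial 3β hydrogen, giving 3S) are set by the binding pocket of the variant chosen in the screen.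

Step 6
Reactants: 7 3β-hydroxyeremophila-9,11-dien-8-one
Product: 8 3β-acetoxyeremophila-9,11-dien-8-one
Conditions: Ac2O, pyridine, DMAP (cat.), CH2Cl2, 0 °C
Reagents that add atoms: acetic anhydride, CC(=O)OC(C)=O
Why: DMAP-catalysed acylation of the only hydroxyl, a hindered axial secondary alcohol; low temperature and short contact with the amine should keep the β,γ-unsaturated ketone from isomerising.

Step 7
Reactants: 8 3β-acetoxyeremophila-9,11-dien-8-one
Product: 9 3β-acetoxyeremophila-9,11-dien-8β-ol
Conditions: NaBH4, CeCl3·7H2O, MeOH, −78 °C
Reagents that add atoms: none
Why: Luche reduction, 1,2-selective for the enone: hydride adds axially from the α face, anti to the axial C5 methyl, and gives the pseudo-equatorial 8β-alcohol (as steroidal 4-en-3-ones give 3β-alcohols). The acetate survives and C7 is not enolised at this temperature.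

Step 8
Reactants: 9 3β-acetoxyeremophila-9,11-dien-8β-ol
Product: 10 3β-acetoxy-9β,10β-epoxyeremophil-11-en-8β-ol
Conditions: VO(acac)2 (cat.), tBuOOH, CH2Cl2, 0 → 25 °C
Reagents that add atoms: tert-butyl hydroperoxide, CC(C)(C)OO
Why: Hydroxyl-directed vanadium-catalysed epoxidation: the vanadium alkoxide–peroxide delivers oxygen to the alkene face that bears the 8β-hydroxyl, so the 9β,10β-epoxide forms despite the C5 methyl on that face, as steroidal 4-en-3β-ols give 4β,5β-epoxides. The allylic C9=C10 alkene reacts much faster than the homoallylic isopropenyl alkene.

Step 9
Reactants: 10 3β-acetoxy-9β,10β-epoxyeremophil-11-en-8β-ol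
Product: 11 3β-acetoxy-9β,10β-epoxyeremophil-11-en-8-one
Conditions: Dess–Martin periodinane, NaHCO3, CH2Cl2, 0 → 25 °C
Reagents that add atoms: none
Why: Dess–Martin oxidation under buffered, non-basic conditions returns the C8 ketone without opening the epoxide, epimerising C7 or moving the isopropenyl alkene; no stereocentre is touched.

Step 10
Reactants: 11 3β-acetoxy-9β,10β-epoxyeremophil-11-en-8-one; 12 angelic acid
Product: 13 3β-acetoxy-9α-angeloyloxy-10β-hydroxyeremophil-11-en-8-one
Conditions: 12 (2.0 equiv), Cs2CO3 (0.5 equiv), DMF, 40 °C
Reagents that add atoms: none
Why: SN2 opening of an α,β-epoxy ketone at the α-carbon: the caesium carboxylate attacks C9, which is activated by the C8 carbonyl, from the α face anti to the epoxide oxygen, while the fully substituted C10 cannot be attacked; inversion gives the 9α ester and the 10β-hydroxyl. The excess free acid protonates the alkoxide and keeps the medium too weakly basic for β-elimination of the new hydroxyl or for migration of the isopropenyl alkene. Because the angelate enters as a nucleophile, its Z geometry is not at risk.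

Step 11
Reactants: 13 3β-acetoxy-9α-angeloyloxy-10β-hydroxyeremophil-11-en-8-one
Product: 14 3β-acetoxy-9α-angeloyloxy-10β-hydroxy-13-noreremophilane-8,11-dione (C7 epimers and enol forms)
Conditions: OsO4 (cat.), NaIO4, 2,6-lutidine, dioxane/H2O 3:1, 25 °C
Reagents that add atoms: osmium tetroxide (catalytic oxygen carrier), O=[Os](=O)(=O)=O; sodium periodate (terminal oxidant), [Na+].[O-]I(=O)(=O)=O
Why: Lemieux–Johnson oxidation: OsO4 dihydroxylates the electron-rich 1,1-disubstituted alkene much faster than the conjugated, trisubstituted angelate, and periodate cleaves the diol to the methyl ketone (C11, C12) with loss of C13. C7 becomes the central carbon of a β-diketone, so its configuration no longer matters.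

Step 12
Reactants: 14 3β-acetoxy-9α-angeloyloxy-10β-hydroxy-13-noreremophilane-8,11-dione
Product: 17 3β-acetoxy-9α-angeloyloxy-10β-hydroxy-13-noreremophil-6-ene-8,11-dione (target), via C7 phenylselenide 15 (not isolated), via C7 selenoxide 16 (not isolated)
Conditions: PhSeCl, pyridine, CH2Cl2, 0 °C; aq. HCl wash; then 30% H2O2, CH2Cl2, 0 → 25 °C
Reagents that add atoms: none
Why: Selenoxide syn-elimination on a β-diketone: the enol of 14 is selenenylated at C7, oxidation gives the selenoxide, and this eliminates at or below room temperature; only C6 offers a β-hydrogen, so the C6=C7 alkene forms. The same reaction type converts 2-acetylcyclohexanone into 2-acetylcyclohex-2-enone, and here the quaternary C5 blocks tautomerisation of the product.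

## Compound list

1 | (2E,6E)-farnesol | CC(C)=CCC/C(C)=C/CC/C(C)=C/CO | starting material
2 | (2E,6E)-farnesyl chloride | CC(C)=CCC/C(C)=C/CC/C(C)=C/CCl | intermediate
3 | (2E,6E)-farnesyl diphosphate, trisammonium salt | CC(C)=CCC/C(C)=C/CC/C(C)=C/COP(=O)([O-])OP(=O)([O-])[O-].[NH4+].[NH4+].[NH4+] | intermediate
4 | (S)-germacrene A, (1(10)E,4E,7S)-germacra-1(10),4,11-triene | CC(=C)[C@H]1CC/C(C)=C/CC/C(C)=C/C1 | intermediate (not isolated)
5 | (+)-aristolochene, (4S,5R,7S)-eremophila-9,11-diene | CC(=C)[C@H]1CC=C2CCC[C@H](C)[C@@]2(C)C1 | intermediate
6 | (4S,5R,7S)-eremophila-9,11-dien-8-one | CC(=C)[C@H]1C(=O)C=C2CCC[C@H](C)[C@@]2(C)C1 | intermediate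
7 | 3β-hydroxyeremophila-9,11-dien-8-one (3S,4R,5R,7S) | CC(=C)[C@H]1C(=O)C=C2CC[C@H](O)[C@H](C)[C@@]2(C)C1 | intermediate
8 | 3β-acetoxyeremophila-9,11-dien-8-one | CC(=C)[C@H]1C(=O)C=C2CC[C@H](OC(C)=O)[C@H](C)[C@@]2(C)C1 | intermediate
9 | 3β-acetoxyeremophila-9,11-dien-8β-ol | CC(=C)[C@H]1[C@H](O)C=C2CC[C@H](OC(C)=O)[C@H](C)[C@@]2(C)C1 | intermediate
10 | 3β-acetoxy-9β,10β-epoxyeremophil-11-en-8β-ol | CC(=C)[C@H]1[C@H](O)[C@@H]2O[C@@]23CC[C@H](OC(C)=O)[C@H](C)[C@@]3(C)C1 | intermediate
11 | 3β-acetoxy-9β,10β-epoxyeremophil-11-en-8-one | CC(=C)[C@H]1C(=O)[C@@H]2O[C@@]23CC[C@H](OC(C)=O)[C@H](C)[C@@]3(C)C1 | intermediate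
12 | angelic acid, (Z)-2-methylbut-2-enoic acid | C/C=C(/C)C(=O)O | starting material
13 | 3β-acetoxy-9α-angeloyloxy-10β-hydroxyeremophil-11-en-8-one (7α-isopropenyl) | C/C=C(/C)C(=O)O[C@@H]1C(=O)[C@H](C(C)=C)C[C@]2(C)[C@@H](C)[C@@H](OC(C)=O)CC[C@]12O | intermediate
14 | 3β-acetoxy-9α-angeloyloxy-10β-hydroxy-13-noreremophilane-8,11-dione (C7 not defined; keto form shown) | C/C=C(/C)C(=O)O[C@@H]1C(=O)C(C(C)=O)C[C@]2(C)[C@@H](C)[C@@H](OC(C)=O)CC[C@]12O | intermediate
15 | 7-phenylselanyl derivative of 14 (C7 not defined) | C/C=C(/C)C(=O)O[C@@H]1C(=O)C([Se]c3ccccc3)(C(C)=O)C[C@]2(C)[C@@H](C)[C@@H](OC(C)=O)CC[C@]12O | intermediate (not isolated)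
16 | selenoxide of 15 (C7 and Se not defined) | C/C=C(/C)C(=O)O[C@@H]1C(=O)C([Se](=O)c3ccccc3)(C(C)=O)C[C@]2(C)[C@@H](C)[C@@H](OC(C)=O)CC[C@]12O | intermediate (not isolated)
17 | 3β-acetoxy-9α-angeloyloxy-10β-hydroxy-13-noreremophil-6-ene-8,11-dione (3S,4R,5R,9S,10R), CNP0196241.1 | C/C=C(/C)C(=O)O[C@@H]1C(=O)C(C(C)=O)=C[C@]2(C)[C@@H](C)[C@@H](OC(C)=O)CC[C@]12O | target

## Step count and least certain steps

Total step count: 12. Longest linear sequence: 12 steps, from 1 to 17; 12 is bought and enters at step 10.

**Step 5 (C3 hydroxylation).** The most likely failure is misplaced oxygen transfer: epoxidation of the isopropenyl alkene, hydroxylation at the allylic C1 or on the isopropenyl methyl, or abstraction of the equatorial 3α hydrogen. The substrate offers weaker C–H bonds and a reactive alkene, and only the pocket of the variant steers the oxidant to C3. The fallback gives up stereoselective hydroxylation and asks the biocatalyst only for site selectivity; the configuration is then set chemically. It sets out from 6. Whole cells expressing the C3-oxygenating P450 of a fungal aristolochene-derived pathway (with its reductase) are fed with 6; whichever epimer forms is accepted, for instance 3α-hydroxyeremophila-9,11-dien-8-one F1. Dess–Martin oxidation gives eremophila-9,11-diene-3,8-dione F2. LiBH(sBu)3 (1 equiv, THF, −78 °C) then reduces the saturated, more electrophilic C3 ketone in preference to the conjugated, β,β-disubstituted C8 ketone. Hydride enters equatorially from the α face because the axial β trajectory is blocked by the syn-axial C5 methyl, which gives the axial 3β-alcohol. The fallback comes back to the route at 7.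

**Step 10 (angelate opening).** The most likely failure is a substitution that is too slow. Angelate is a weak, α-branched nucleophile and C9 sits beside a fully substituted carbon. Slower base-mediated processes could then take over: β-elimination of the C10 hydroxyl from the product and migration of the isopropenyl alkene into conjugation. The fallback separates C–O bond formation from introduction of the angeloyl group. It sets out from 11. Caesium formate with formic acid in DMF at 25 °C, a smaller and better nucleophile, should give 3β-acetoxy-9α-formyloxy-10β-hydroxyeremophil-11-en-8-one F3. Brief methanolysis (KHCO3, MeOH, 0 °C) removes the formate much faster than the hindered C3 acetate and gives 3β-acetoxy-9α,10β-dihydroxyeremophil-11-en-8-one F4. Yamaguchi esterification with 12 (2,4,6-trichlorobenzoyl chloride, Et3N; then F4, toluene, 80 °C) acylates the secondary C9 hydroxyl only, with the mixed anhydride chosen because it carries angelic acid over without isomerisation. The fallback comes back at 13.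

**Step 3 (key step).** The most likely failure is incomplete turnover at preparative scale: product inhibition, magnesium-promoted hydrolysis of 3 in the buffer, and premature release of 4. A purified enzyme working on an added, labile substrate has little room for scale. The fallback moves the reaction into the cell. It sets out from 3, which an E. coli or yeast strain with a strengthened mevalonate pathway makes from glucose and hands directly to the co-expressed cyclase; 5 collects in a dodecane overlay. Steps 1 and 2 are then not needed, and the fallback comes back at 5. It makes no new compound (F0).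

**Step 4 (allylic oxidation).** The most likely failures are loss of regiocontrol (oxidation at C1, or at C7 and the isopropenyl methyl) and over-oxidation, because the hydrocarbon has three allylic sites and the reagent is used in large excess. The fallback replaces hydrogen abstraction by an ene reaction. It sets out from 5. The Schenck ene reaction with singlet oxygen (O2, tetraphenylporphyrin, hν, CH2Cl2, 0 °C) takes hydrogen from C8, on the more crowded side of the alkene, and should give 10α-hydroperoxyeremophila-8,11-diene F5. Allylic (Schenck) rearrangement in CHCl3 at 25 °C moves the hydroperoxide to C8 and gives 8α-hydroperoxyeremophila-9,11-diene F6. Kornblum–DeLaMare dehydration (Ac2O, pyridine, 0 °C) gives the ketone, following the course known for steroidal 5-enes. The fallback comes back at 6.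

**Step 12 (selenoxide elimination).** The most likely failures are loss of the product to conjugate addition (of benzeneselenenic acid or of H2O2, which would epoxidise the doubly activated alkene) and selenenylation at a site other than C7. The fallback introduces the alkene before the second carbonyl exists. It sets out from 13. Dehydrogenation with 2-iodoxybenzoic acid (DMSO, 65 °C) can only run towards C6, since C10 has no hydrogen, and gives 3β-acetoxy-9α-angeloyloxy-10β-hydroxyeremophila-6,11-dien-8-one F7. Lemieux–Johnson cleavage of its terminal alkene (OsO4 cat., NaIO4, 2,6-lutidine) then gives the acetyl group. The fallback comes back at 17 without passing through 14.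

## Further compounds

F0 | step 3 | none | none
F1 | step 5 | 3α-hydroxyeremophila-9,11-dien-8-one | CC(=C)[C@H]1C(=O)C=C2CC[C@@H](O)[C@H](C)[C@@]2(C)C1
F2 | step 5 | eremophila-9,11-diene-3,8-dione | CC(=C)[C@H]1C(=O)C=C2CCC(=O)[C@H](C)[C@@]2(C)C1
F3 | step 10 | 3β-acetoxy-9α-formyloxy-10β-hydroxyeremophil-11-en-8-one | O=CO[C@@H]1C(=O)[C@H](C(C)=C)C[C@]2(C)[C@@H](C)[C@@H](OC(C)=O)CC[C@]12O
F4 | step 10 | 3β-acetoxy-9α,10β-dihydroxyeremophil-11-en-8-one | O[C@@H]1C(=O)[C@H](C(C)=C)C[C@]2(C)[C@@H](C)[C@@H](OC(C)=O)CC[C@]12O
F5 | step 4 | 10α-hydroperoxyeremophila-8,11-diene | CC(=C)[C@H]1C=C[C@]2(OO)CCC[C@H](C)[C@@]2(C)C1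
F6 | step 4 | 8α-hydroperoxyeremophila-9,11-diene | CC(=C)[C@H]1[C@@H](OO)C=C2CCC[C@H](C)[C@@]2(C)C1
F7 | step 12 | 3β-acetoxy-9α-angeloyloxy-10β-hydroxyeremophila-6,11-dien-8-one | C/C=C(/C)C(=O)O[C@@H]1C(=O)C(C(C)=C)=C[C@]2(C)[C@@H](C)[C@@H](OC(C)=O)CC[C@]12O
A1 | alternative 1 | cis-fused oxasilolane (C10–O–SiMe2–C14–C5) with C8 silyl ether, C3 ketone and C4 methyl | C1[C@@H](O[Si](C)(C)C(C)(C)C)CC[C@]2(C[Si](C)(C)O3)[C@@H](C)C(=O)CC[C@]123
A2 | alternative 1 | C10 O-(bromomethyl)dimethylsilyl ether of the C4=C5 enone | C1[C@@H](O[Si](C)(C)C(C)(C)C)CCC2=C(C)C(=O)CC[C@]12O[Si](C)(C)CBr
A3 | alternative 2 | cis-fused C10-hydroxy C3 ketone with C8 dioxolane | C1C3(OCCO3)CC[C@]2(C)[C@@H](C)C(=O)CC[C@]12O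
A4 | alternative 2 | cyclopropanol precursor with C10 ketone and C8 dioxolane | O=C1CC2(OCCO2)CC[C@]1(C)[C@@H](C)C1(O)CC1
A5 | alternative 3 | 2-allyl-4,4-dimethoxy-2,3-dimethylcyclohexan-1-one | C=CC[C@]1(C)[C@@H](C)C(OC)(OC)CCC1=O
A6 | alternative 3 | 4,4-dimethoxy-2-methylcyclohex-2-en-1-one | CC1=CC(OC)(OC)CCC1=O
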